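**Plan** (labels: ring E = benzo ring of the dihydrobenzofuran, DHB; ring D = resorcinol ring on DHB C-3; ring B = resorcinol ring of the indane; ArF, ArC, ArA = 4-oxyphenyl groups on DHB C-2, on the eight-ring CH next to ring D, and on indane C-1)
1. Retrosynthetic cuts, in order: the eight O–Me bonds; the indane bonds C1–C7a (Friedel–Crafts) and C1–C2 (benzyl Grignard on a ring ketone); the eight-ring bond CH(ArC)–CH(ring B) (benzhydryl cation onto an enol); the formyl and acyl side chains on rings D and E; DHB C2–ArF (decarboxylative arylation); the DHB ring itself, traced back to a six-membered lactone; the coumarin (Pechmann).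
2. Forward ring order: ring E is annulated with the lactone (ring D already on C-4); the lactone is contracted to the dihydrofuran; the eight-membered carbocycle is closed between rings D and E; the cyclopentane of the indane comes last.
3. Enabling feature: DHB atoms O1, C7a, C3a and C3(H)(ring D) are the phenol oxygen, the two arene carbons and the β-carbon of a 4-arylcoumarin, and DHB C-2 is its α-carbon. Only the lactone carbonyl between O1 and C-2 has to leave the ring, and it leaves as a CO2H on C-2 that is later exchanged for ArF.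
4. Stereochemistry: DHB C-3 by Cu–H catalysis (the only catalyst-set centre); DHB C-2 trans to it by substrate control; the two eight-ring CH centres by substrate-controlled closure and epimerisation α to the ketone; the last two indane centres together in the final cationic cyclisation (all-trans indane, trans ring fusion).

Key step: step 4

Assumption: the enantiomer of the SEGPHOS ligand in step 3 is taken to be the one that gives the 4R lactone; if the sense of induction is opposite, the antipodal ligand is used.
Assumption: 3,5-dimethoxybenzylmagnesium chloride (15) is taken as a commercial solution; otherwise it is made from the benzyl chloride and Mg.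

Step 1
Reactants: 1 3,5-dihydroxybenzoic acid; 2 ethyl 3-(3,5-dimethoxyphenyl)-3-oxopropanoate
Product: 3 4-(3,5-dimethoxyphenyl)-7-hydroxy-2-oxo-2H-chromene-5-carboxylic acid
Conditions: MeSO3H, 40 °C
Reagents that add atoms: none
Why: Pechmann condensation: transesterification of one phenol OH by the β-keto ester, then intramolecular hydroxyalkylation and dehydration at the ring carbon para to the second OH (the two such carbons are equivalent), should give the 4-aryl-7-hydroxycoumarin with CO2H at C-5; no stereocentre is formed.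

Step 2
Reactants: 3 4-(3,5-dimethoxyphenyl)-7-hydroxy-2-oxo-2H-chromene-5-carboxylic acid
Product: 4 methyl 4-(3,5-dimethoxyphenyl)-7-methoxy-2-oxo-2H-chromene-5-carboxylate
Conditions: MeI, K2CO3, DMF, rt
Reagents that add atoms: iodomethane CI
Why: O-alkylation (Williamson ether synthesis and carboxylate esterification) should methylate the phenol and the acid in one operation and leave the lactone intact; no stereocentre is formed.

Step 3
Reactants: 4 methyl 4-(3,5-dimethoxyphenyl)-7-methoxy-2-oxo-2H-chromene-5-carboxylate
Product: 6 methyl (3S,4R)-3-bromo-4-(3,5-dimethoxyphenyl)-7-methoxy-2-oxochromane-5-carboxylate, via silyl ketene acetal 5 (not isolated)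
Conditions: Cu(OAc)2·H2O (3 mol %), (R)-DTBM-SEGPHOS (3 mol %), (EtO)2MeSiH, PhMe, 0 °C → rt; then NBS (1.0 equiv), THF, −78 °C
Reagents that add atoms: N-bromosuccinimide O=C1CCC(=O)N1Br
Why: Copper hydride-catalysed asymmetric 1,4-reduction of a 4-arylcoumarin should deliver hydride to one face of C-4 under ligand control (4R); the silyl ketene acetal formed is inert to further reduction and should be brominated by NBS anti to the C-4 aryl group (3S, trans; the C-3 configuration is not critical).

Step 4
Reactants: 6 methyl (3S,4R)-3-bromo-4-(3,5-dimethoxyphenyl)-7-methoxy-2-oxochromane-5-carboxylate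
Product: 8 (2R,3R)-3-(3,5-dimethoxyphenyl)-6-methoxy-4-(methoxycarbonyl)-2,3-dihydro-1-benzofuran-2-carboxylic acid, via ring-opened dilithium salt 7 (not isolated)
Conditions: LiOH, THF/H2O, 0 °C → rt; then 1 M HCl
Reagents that add atoms: lithium hydroxide [Li+].[OH-]
Why: Hydroxide should open the aryl lactone by acyl substitution to the phenoxide/α-bromocarboxylate 7, whose phenoxide oxygen then displaces bromide, so the six-membered lactone ring (O1, C2, C3, C4, C4a, C8a) becomes the five-membered dihydrofuran ring (O1, former C3, C4, C4a, C8a) and the former carbonyl carbon is expelled as an exocyclic CO2H. The closest known reaction type is the Perkin rearrangement (coumarin to benzofuran ring contraction of 3-halocoumarins) and its saturated counterpart, the base-induced contraction of α-halo or α-sulfonyloxy δ-lactones to tetrahydrofuran-2-carboxylates. The only ring closed is the dihydrofuran, by a 5-exo-tet SN2 O-alkylation. The new C-2 centre arises by inversion at the bromide-bearing carbon, so the trans (3S) bromide should give the trans (2R) acid, while C-3 (set in step 3) is neither acidic nor involved in bond making and is kept. The step needs substitution to beat E2 loss of HBr back to the coumarin (which would erase C-3) and lactone cleavage to beat hydrolysis of the methyl benzoate; the first is secured by the fast five-ring closure of a phenoxide held next to the secondary bromide at 0 °C, the second by the much higher electrophilicity of the aryl-ester lactone and the ortho-hindered position of the benzoate. Any cis acid from minor cis bromide is harmless, because C-2 becomes planar in step 5.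

Step 5
Reactants: 8 (2R,3R)-3-(3,5-dimethoxyphenyl)-6-methoxy-4-(methoxycarbonyl)-2,3-dihydro-1-benzofuran-2-carboxylic acid; 9 4-iodoanisole
Product: 10 methyl (2R,3R)-3-(3,5-dimethoxyphenyl)-6-methoxy-2-(4-methoxyphenyl)-2,3-dihydro-1-benzofuran-4-carboxylate
Conditions: Ir[dF(CF3)ppy]2(dtbbpy)PF6 (1 mol %), NiCl2·glyme (10 mol %), dtbbpy (15 mol %), Cs2CO3, DMF, blue LEDs, rt
Reagents that add atoms: none
Why: Nickel/photoredox decarboxylative arylation of an α-oxy acid: oxidation of the carboxylate and loss of CO2 should give the planar α-aryloxy radical at C-2, which the aryl–nickel species captures anti to the C-3 aryl group, giving the 2,3-trans (2R) product, also the thermodynamic isomer.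

Step 6
Reactants: 10 methyl (2R,3R)-3-(3,5-dimethoxyphenyl)-6-methoxy-2-(4-methoxyphenyl)-2,3-dihydro-1-benzofuran-4-carboxylate
Product: 11 (2R,3R)-3-(3,5-dimethoxyphenyl)-N,6-dimethoxy-2-(4-methoxyphenyl)-N-methyl-2,3-dihydro-1-benzofuran-4-carboxamide
Conditions: MeNH(OMe)·HCl, i-PrMgCl, THF, −20 → 0 °C
Reagents that add atoms: N,O-dimethylhydroxylamine hydrochloride CNOC.Cl
Why: Aminolysis of the ester by the magnesium amide (Weinreb amide formation) should proceed without touching the two benzylic stereocentres, which carry no acidic hydrogen.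

Step 7
Reactants: 11 (2R,3R)-3-(3,5-dimethoxyphenyl)-N,6-dimethoxy-2-(4-methoxyphenyl)-N-methyl-2,3-dihydro-1-benzofuran-4-carboxamide
Product: 13 (2R,3R)-3-(2-formyl-3,5-dimethoxyphenyl)-N,6-dimethoxy-2-(4-methoxyphenyl)-N-methyl-2,3-dihydro-1-benzofuran-4-carboxamide, via aryl iminium chloride 12 (not isolated)
Conditions: POCl3, DMF, 0 → 60 °C; then aq. NaOAc
Reagents that add atoms: N,N-dimethylformamide CN(C)C=O; water O
Why: Vilsmeier–Haack formylation should occur on ring D, the only ring activated by two methoxy groups and not deactivated by a carbonyl group, at the carbon para to one OMe and next to the C-3 attachment (the two ortho carbons are equivalent); no stereocentre is formed.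

Step 8
Reactants: 13 (2R,3R)-3-(2-formyl-3,5-dimethoxyphenyl)-N,6-dimethoxy-2-(4-methoxyphenyl)-N-methyl-2,3-dihydro-1-benzofuran-4-carboxamide; 14 4-methoxyphenylmagnesium bromide; 15 3,5-dimethoxybenzylmagnesium chloride
Product: 17 2-(3,5-dimethoxyphenyl)-1-[(2R,3R)-3-{2-[hydroxy(4-methoxyphenyl)methyl]-3,5-dimethoxyphenyl}-6-methoxy-2-(4-methoxyphenyl)-2,3-dihydro-1-benzofuran-4-yl]ethan-1-one (carbinol epimers), via bromomagnesium alkoxide 16 (not isolated)
Conditions: 14 (1.1 equiv), THF, −78 °C; then 15 (3 equiv), 0 °C → rt; aq. NH4Cl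
Reagents that add atoms: none
Why: Chemoselective Grignard additions: the aryl Grignard should add to the aldehyde at −78 °C, where the Weinreb amide is inert, and the benzyl Grignard then turns the amide into the ketone through the stable chelated tetrahedral intermediate (Weinreb ketone synthesis); the carbinol centre forms as a mixture, which does not matter because it is ionised in step 9.

Step 9
Reactants: 17 2-(3,5-dimethoxyphenyl)-1-[(2R,3R)-3-{2-[hydroxy(4-methoxyphenyl)methyl]-3,5-dimethoxyphenyl}-6-methoxy-2-(4-methoxyphenyl)-2,3-dihydro-1-benzofuran-4-yl]ethan-1-one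
Product: 19 eight-membered ring ketone (DHB 2R,3R; CH(ArC) R; CH(ring B) R; the two aryl groups trans), via bis-silyl intermediate 18 (not isolated)
Conditions: TMSOTf (3 equiv), i-Pr2NEt (2.2 equiv), CH2Cl2 (2 mM), 0 °C → rt; aq. NaHCO3; then DBU, CH2Cl2, rt
Reagents that add atoms: none
Why: One-pot enol silane formation and SN1 (Mukaiyama-type) alkylation: TMSOTf should ionise the doubly aryl-stabilised benzhydryl silyl ether, and the enol silane carbon captures the cation in an 8-ring closure (no carbon of ring E can reach the cation, and ring B could only close a ten-membered ring); the anisyl group is expected to take the pseudo-equatorial position on the face away from DHB C-2, and DBU then equilibrates the centre α to the ketone to the trans arrangement of the two aryl groups.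

Step 10
Reactants: 19 eight-membered ring ketone; 20 4-methoxybenzylmagnesium chloride
Product: 21 tertiary alcohol from 1,2-addition of the 4-methoxybenzyl group to the ring ketone of 19 (carbinol epimers)
Conditions: CeCl3, THF, −78 °C
Reagents that add atoms: none
Why: 1,2-Addition of the benzylcerium reagent (from the Grignard reagent and CeCl3) should outrun enolisation of the hindered α-aryl ketone; the new carbinol centre does not matter because it is ionised in step 11.

Step 11
Reactants: 21 tertiary alcohol
Product: 23 octa-O-methylstenophyllol B, via benzylidene alkene 22 (not isolated)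
Conditions: TFA, CH2Cl2, −30 → 0 °C
Reagents that add atoms: none
Why: Cationic cascade ending in an intramolecular Friedel–Crafts alkylation: ionisation of the tertiary benzylic alcohol, loss of a proton to alkene 22 (or a direct 1,2-hydride shift) and reprotonation should give the 4-methoxybenzyl cation, which the ring-B carbon ortho to the ring junction and para to OMe attacks 5-exo; the two new centres are set together under substrate control, the equilibrating cation closing through the transition state that places the three contiguous cyclopentane substituents all-trans (trans 5–8 ring fusion, ArA anti to ring E).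

Step 12
Reactants: 23 octa-O-methylstenophyllol B
Product: 24 stenophyllol B
Conditions: BBr3, CH2Cl2, −78 °C → rt; then H2O
Reagents that add atoms: none
Why: Lewis acid cleavage of the eight aryl methyl ethers; if the benzylic C2–O bond of the DHB opens under these conditions it can only reclose to the trans ring, since no carbon nucleophile is within reach of C-2, and no other stereocentre is affected.

**Compound list**
1 | 3,5-dihydroxybenzoic acid | OC(=O)c1cc(O)cc(O)c1 | starting material
2 | ethyl 3-(3,5-dimethoxyphenyl)-3-oxopropanoate | CCOC(=O)CC(=O)c1cc(OC)cc(OC)c1 | starting material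
3 | 4-(3,5-dimethoxyphenyl)-7-hydroxy-2-oxo-2H-chromene-5-carboxylic acid | OC(=O)c1cc(O)cc2oc(=O)cc(-c3cc(OC)cc(OC)c3)c12 | intermediate
4 | methyl 4-(3,5-dimethoxyphenyl)-7-methoxy-2-oxo-2H-chromene-5-carboxylate | COC(=O)c1cc(OC)cc2oc(=O)cc(-c3cc(OC)cc(OC)c3)c12 | intermediate
5 | methyl (4R)-2-{[diethoxy(methyl)silyl]oxy}-4-(3,5-dimethoxyphenyl)-7-methoxy-4H-chromene-5-carboxylate (silyl ketene acetal) | COc1cc(OC)cc(c1)[C@@H]1c2c(cc(OC)cc2C(=O)OC)OC(O[Si](C)(OCC)OCC)=C1 | intermediate
6 | methyl (3S,4R)-3-bromo-4-(3,5-dimethoxyphenyl)-7-methoxy-2-oxochromane-5-carboxylate | COc1cc(OC)cc(c1)[C@@H]1c2c(cc(OC)cc2C(=O)OC)OC(=O)[C@H]1Br | intermediate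
7 | dilithium (2S,3R)-2-bromo-3-(3,5-dimethoxyphenyl)-3-[4-methoxy-2-(methoxycarbonyl)-6-oxidophenyl]propanoate | COc1cc(OC)cc(c1)[C@@H]([C@H](Br)C(=O)[O-])c1c([O-])cc(OC)cc1C(=O)OC.[Li+].[Li+] | intermediate
8 | (2R,3R)-3-(3,5-dimethoxyphenyl)-6-methoxy-4-(methoxycarbonyl)-2,3-dihydro-1-benzofuran-2-carboxylic acid | COc1cc(OC)cc(c1)[C@@H]1c2c(cc(OC)cc2C(=O)OC)O[C@H]1C(=O)O | intermediate
9 | 4-iodoanisole | COc1ccc(I)cc1 | starting material
10 | methyl (2R,3R)-3-(3,5-dimethoxyphenyl)-6-methoxy-2-(4-methoxyphenyl)-2,3-dihydro-1-benzofuran-4-carboxylate | COc1cc(OC)cc(c1)[C@@H]1c2c(cc(OC)cc2C(=O)OC)O[C@H]1c1ccc(OC)cc1 | intermediate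
11 | (2R,3R)-3-(3,5-dimethoxyphenyl)-N,6-dimethoxy-2-(4-methoxyphenyl)-N-methyl-2,3-dihydro-1-benzofuran-4-carboxamide | COc1cc(OC)cc(c1)[C@@H]1c2c(cc(OC)cc2C(=O)N(C)OC)O[C@H]1c1ccc(OC)cc1 | intermediate
12 | aryl iminium chloride: the ArCH=NMe2+ Cl− precursor of aldehyde 13 | C[N+](C)=Cc1c(OC)cc(OC)cc1[C@@H]1c2c(cc(OC)cc2C(=O)N(C)OC)O[C@H]1c1ccc(OC)cc1.[Cl-] | intermediate
13 | (2R,3R)-3-(2-formyl-3,5-dimethoxyphenyl)-N,6-dimethoxy-2-(4-methoxyphenyl)-N-methyl-2,3-dihydro-1-benzofuran-4-carboxamide | O=Cc1c(OC)cc(OC)cc1[C@@H]1c2c(cc(OC)cc2C(=O)N(C)OC)O[C@H]1c1ccc(OC)cc1 | intermediate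
14 | 4-methoxyphenylmagnesium bromide | COc1ccc([Mg]Br)cc1 | starting material
15 | 3,5-dimethoxybenzylmagnesium chloride | COc1cc(C[Mg]Cl)cc(OC)c1 | starting material
16 | bromomagnesium alkoxide of the benzhydrol formed from 13 and 14 (Weinreb amide still intact; carbinol epimers) | COc1ccc(cc1)C(O[Mg]Br)c1c(OC)cc(OC)cc1[C@@H]1c2c(cc(OC)cc2C(=O)N(C)OC)O[C@H]1c1ccc(OC)cc1 | intermediate
17 | 2-(3,5-dimethoxyphenyl)-1-[(2R,3R)-3-{2-[hydroxy(4-methoxyphenyl)methyl]-3,5-dimethoxyphenyl}-6-methoxy-2-(4-methoxyphenyl)-2,3-dihydro-1-benzofuran-4-yl]ethan-1-one (carbinol epimers) | COc1ccc(cc1)C(O)c1c(OC)cc(OC)cc1[C@@H]1c2c(cc(OC)cc2C(=O)Cc2cc(OC)cc(OC)c2)O[C@H]1c1ccc(OC)cc1 | intermediate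
18 | bis(trimethylsilyl) derivative of 17: trimethylsilyl enol ether of the ketone and trimethylsilyl ether of the benzhydrol | COc1ccc(cc1)C(O[Si](C)(C)C)c1c(OC)cc(OC)cc1[C@@H]1c2c(cc(OC)cc2C(O[Si](C)(C)C)=Cc2cc(OC)cc(OC)c2)O[C@H]1c1ccc(OC)cc1 | intermediate
19 | eight-membered ring ketone: the (2R,3R)-DHB in which the ring-D carbon ortho to DHB C-3 and DHB C-4 are bridged by CH(4-methoxyphenyl)–CH(3,5-dimethoxyphenyl)–C(=O); CH(ArC) R, CH(ring B) R, aryl groups trans | COc1cc(OC)cc(c1)[C@H]1[C@H](c2ccc(OC)cc2)c2c(OC)cc(OC)cc2[C@@H]2c3c(cc(OC)cc3C1=O)O[C@H]2c1ccc(OC)cc1 | intermediate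
20 | 4-methoxybenzylmagnesium chloride | COc1ccc(C[Mg]Cl)cc1 | starting material
21 | tertiary alcohol: 19 with C(OH)(CH2-4-methoxyphenyl) in place of the ring C=O (carbinol epimers) | COc1cc(OC)cc(c1)[C@H]1[C@H](c2ccc(OC)cc2)c2c(OC)cc(OC)cc2[C@@H]2c3c(cc(OC)cc3C1(O)Cc1ccc(OC)cc1)O[C@H]2c1ccc(OC)cc1 | intermediate
22 | benzylidene alkene: 19 with C=CH(4-methoxyphenyl) in place of the ring C=O | COc1cc(OC)cc(c1)[C@H]1[C@H](c2ccc(OC)cc2)c2c(OC)cc(OC)cc2[C@@H]2c3c(cc(OC)cc3C1=Cc1ccc(OC)cc1)O[C@H]2c1ccc(OC)cc1 | intermediate
23 | octa-O-methylstenophyllol B (DHB C-2 R, C-3 R; CH(ArC) R; indane C-3 R; indane C-2 S; indane C-1 S) | COc1ccc([C@H]2c3c(OC)cc(OC)cc3[C@H]3[C@H](c4ccc(OC)cc4)c4c(OC)cc(OC)cc4[C@@H]4c5c(cc(OC)cc5[C@H]23)O[C@H]4c2ccc(OC)cc2)cc1 | intermediate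
24 | stenophyllol B | Oc1ccc([C@H]2c3c(O)cc(O)cc3[C@H]3[C@H](c4ccc(O)cc4)c4c(O)cc(O)cc4[C@@H]4c5c(cc(O)cc5[C@H]23)O[C@H]4c2ccc(O)cc2)cc1 | target

Total step count: 12. Longest linear sequence: 12 steps (1 → 24); compounds 2, 9, 14, 15 and 20 are bought.

**The three steps most likely to fail**

Step 9. Intermolecular alkylation (oligomerisation) may outrun the eight-membered closure, or the cation may close from the other face and give the epimer at the anisyl-bearing carbon. The fallback sets out from 13 and returns at 19. The aldehyde is masked as the dimethyl acetal F1 (HC(OMe)3, PPTS, MeOH). Benzyl Grignard 15 then converts the Weinreb amide into the keto acetal F2. Mild hydrolysis (PPTS, acetone/H2O) gives the keto aldehyde F3. An intramolecular aldol condensation (piperidine, AcOH, PhMe, reflux) closes the eight-membered ring as the cyclic enone F4 under basic conditions, where a Nazarov-type closure onto ring E is not available. Copper-catalysed conjugate addition of 14 (CuBr·SMe2, THF, −40 °C), protonation and DBU equilibration should then give 19; the aryl group now enters a preformed ring and, if needed, a chiral ligand on copper can reinforce the facial choice.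

Step 11. The tertiary cation may fragment (loss of the stabilised benzhydryl cation with opening of the eight-membered ring), or facial control at the two new indane carbons may be poor. The fallback sets out from 19 and returns at 23. Wittig methoxymethylenation (Ph3P=CHOMe from the phosphonium chloride and KHMDS, THF) gives the enol ether F5. Hydrolysis (aq. HCl, THF) gives the ring aldehyde F6, whose α-centre is epimerisable and should settle trans to the neighbouring 3,5-dimethoxyphenyl group. Addition of 14 gives the secondary carbinol F7. TFA in CH2Cl2 ionises it to the same 4-methoxybenzyl cation and the Friedel–Crafts closure gives 23, with the ring-fusion centre fixed before the cation is made.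

Step 5. Oxidative addition of the electron-rich iodide may be slow and capture of the hindered radical inefficient, or the radical may be over-oxidised to the oxocarbenium ion, which would aromatise to the benzofuran and erase C-3. The fallback sets out from 8 and returns at 10. The acid is converted into the N-hydroxyphthalimide ester F8 (N-hydroxyphthalimide, DIC, cat. DMAP, CH2Cl2). F8 is coupled with 9 in a thermal nickel-catalysed reductive cross-electrophile coupling (NiBr2·glyme, dtbbpy, Zn, DMA, rt), which generates the same C-2 radical by reduction and keeps it away from an oxidising photocatalyst.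

**Further compounds**
F1 | step 9 | dimethyl acetal of aldehyde 13 | COC(OC)c1c(OC)cc(OC)cc1[C@@H]1c2c(cc(OC)cc2C(=O)N(C)OC)O[C@H]1c1ccc(OC)cc1
F2 | step 9 | keto acetal: F1 with C(=O)CH2(3,5-dimethoxyphenyl) in place of the Weinreb amide | COC(OC)c1c(OC)cc(OC)cc1[C@@H]1c2c(cc(OC)cc2C(=O)Cc2cc(OC)cc(OC)c2)O[C@H]1c1ccc(OC)cc1
F3 | step 9 | keto aldehyde from hydrolysis of F2 | O=Cc1c(OC)cc(OC)cc1[C@@H]1c2c(cc(OC)cc2C(=O)Cc2cc(OC)cc(OC)c2)O[C@H]1c1ccc(OC)cc1
F4 | step 9 | cyclic enone: eight-membered ring with C(=O)–C(3,5-dimethoxyphenyl)=CH between DHB C-4 and ring D | COc1cc(OC)cc(c1)C1=Cc2c(OC)cc(OC)cc2[C@@H]2c3c(cc(OC)cc3C1=O)O[C@H]2c1ccc(OC)cc1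
F5 | step 11 | methyl enol ether: 19 with C=CH(OMe) in place of the ring C=O | COc1cc(OC)cc(c1)[C@H]1[C@H](c2ccc(OC)cc2)c2c(OC)cc(OC)cc2[C@@H]2c3c(cc(OC)cc3C1=COC)O[C@H]2c1ccc(OC)cc1
F6 | step 11 | ring aldehyde: 19 with CH(CHO) in place of the ring C=O, formyl trans to the neighbouring aryl group | COc1cc(OC)cc(c1)[C@H]1[C@H](c2ccc(OC)cc2)c2c(OC)cc(OC)cc2[C@@H]2c3c(cc(OC)cc3[C@@H]1C=O)O[C@H]2c1ccc(OC)cc1
F7 | step 11 | secondary carbinol: F6 after addition of 14 to the formyl group (carbinol epimers) | COc1cc(OC)cc(c1)[C@H]1[C@H](c2ccc(OC)cc2)c2c(OC)cc(OC)cc2[C@@H]2c3c(cc(OC)cc3[C@@H]1C(O)c1ccc(OC)cc1)O[C@H]2c1ccc(OC)cc1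
F8 | step 5 | N-hydroxyphthalimide ester of acid 8 | COc1cc(OC)cc(c1)[C@@H]1c2c(cc(OC)cc2C(=O)OC)O[C@H]1C(=O)ON1C(=O)c2ccccc2C1=O
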